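**Plan**
- **Cuts, part 1 (flavonol numbering):** the three phenolic MOM ethers go first. Then O1–C2 of ring C is cut and O1 is put back on C3. This contracts the pyranone to a benzofuran-3-one with a spiro oxirane (an aurone epoxide), whose oxirane oxygen is the future 3-OH.
- **Cuts, part 2:** the oxirane oxygen (back to a Z aurone), C2–C3 (aldol condensation with a ring B aldehyde), O1–C3 (phenoxide on a chloroacetyl CH2), C4–C4a (aryllithium on a Weinreb amide), and the aryl–prenyl bonds at C6 and C8 (aryllithium on prenyl bromide).
- **Forward order:** ring A comes from phloroglucinol and is fully substituted first. The five-membered furanone then closes, ring B is attached, the oxirane is added, the furanone is enlarged to six-membered ring C, and deprotection ends the route.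
- **Enabling feature:** in ring C the oxygen-bearing C3 sits between the C4 carbonyl and C2, and C2 is benzylic to ring B with its para 4'-oxygen. C3 can therefore be stored as a ketal-type carbon holding both O1 and the future 3-OH, while C2 readily takes up and releases a halide. The C5 oxygen peri to C4=O, which diverts oxidative chalcone closures to five-membered products, then serves the route.
- **Stereochemistry:** the target has no stereocentre. The Z alkene (thermodynamic) and the two racemic oxirane centres derived from it are transient and become sp2 carbons in the key step.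

Key step: step 9

Remark: prenyl = 3-methylbut-2-en-1-yl and MOM = methoxymethyl. All chiral intermediates are racemic, and stereo marks in their SMILES show one enantiomer only to fix the relative configuration.

Step 1
Reactants: 1 phloroglucinol
Product: 2 1,3,5-tris(methoxymethoxy)benzene
Conditions: NaH, MOMCl, DMF, 0 °C → rt
Reagents that add atoms: chloromethyl methyl ether (MOMCl), COCCl
Why: Williamson-type O-alkylation, in which the hard electrophile MOMCl favours attack at oxygen over carbon and installs three groups that later direct lithiation.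

Step 2
Reactants: 2 1,3,5-tris(methoxymethoxy)benzene; 3 prenyl bromide
Product: 5 1,3,5-tris(methoxymethoxy)-2-prenylbenzene, via aryllithium 4 (not isolated)
Conditions: n-BuLi, THF, 0 °C → rt; then 3, −78 °C → rt
Reagents that add atoms: none
Why: Directed ortho-metalation removes a ring hydrogen flanked by two chelating OMOM groups, and aryllithium 4 should be alkylated by the primary allylic bromide in SN2 fashion to give the linear prenyl group.

Step 3
Reactants: 5 1,3,5-tris(methoxymethoxy)-2-prenylbenzene; 3 prenyl bromide
Product: 7 1,3,5-tris(methoxymethoxy)-2,4-diprenylbenzene, via aryllithium 6 (not isolated)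
Conditions: n-BuLi, THF, 0 °C → rt; then 3, −78 °C → rt
Reagents that add atoms: none
Why: This is a second directed ortho-metalation and alkylation, in which the two remaining ring hydrogens are equivalent and each lies between two OMOM groups, so chelation-guided ring lithiation should win over removal of a benzylic-allylic hydrogen.

Step 4
Reactants: 7 1,3,5-tris(methoxymethoxy)-2,4-diprenylbenzene; 8 2-chloro-N-methoxy-N-methylacetamide
Product: 11 2-chloro-1-[2,4,6-tris(methoxymethoxy)-3,5-diprenylphenyl]ethanone, via aryllithium 9 (not isolated), via lithium hemiaminal alkoxide 10 (not isolated)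
Conditions: n-BuLi, TMEDA, THF, 0 °C; then 8, −78 °C; then AcOH, −78 °C → rt
Reagents that add atoms: none
Why: Directed ortho-metalation is followed by a Weinreb ketone synthesis, and the chelated adduct 10 persists until the cold acidic quench, so neither over-addition nor attack at the C–Cl bond should interfere.

Step 5
Reactants: 11 2-chloro-1-[2,4,6-tris(methoxymethoxy)-3,5-diprenylphenyl]ethanone
Product: 13 4,6-bis(methoxymethoxy)-5,7-diprenylbenzofuran-3(2H)-one, via ortho-hydroxy chloroketone 12 (not isolated)
Conditions: conc. HCl (cat.), MeOH–THF, 0 °C → rt; then K2CO3, rt, N2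
Reagents that add atoms: none
Why: Acid-catalysed acetal exchange should first remove one of the two symmetry-equivalent MOM groups ortho to the ketone, because the carbonyl relays the proton and then locks the freed phenol in a hydrogen-bonded chelate, after which the phenoxide of 12 closes the furanone by an intramolecular Williamson 5-exo-tet displacement of chloride.

Step 6
Reactants: 14 4-hydroxybenzaldehyde
Product: 15 4-(methoxymethoxy)benzaldehyde
Conditions: MOMCl, K2CO3, acetone, rt
Reagents that add atoms: chloromethyl methyl ether (MOMCl), COCCl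
Why: Williamson-type O-alkylation of an acidic phenol under conditions that leave the aldehyde untouched.

Step 7
Reactants: 13 4,6-bis(methoxymethoxy)-5,7-diprenylbenzofuran-3(2H)-one; 15 4-(methoxymethoxy)benzaldehyde
Product: 16 (Z)-4,6,4'-tris(methoxymethoxy)-5,7-diprenylaurone
Conditions: KOH, MeOH, rt → 50 °C, N2
Reagents that add atoms: none
Why: Claisen–Schmidt type aldol condensation at the acidic C2 methylene with E1cB loss of water, giving the Z alkene under thermodynamic control because the aryl group avoids the C3 carbonyl and lies on the side of O1.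

Step 8
Reactants: 16 (Z)-4,6,4'-tris(methoxymethoxy)-5,7-diprenylaurone
Product: 17 aurone epoxide, (2S*,3'S*)-4,6-bis(methoxymethoxy)-3'-[4-(methoxymethoxy)phenyl]-5,7-diprenylspiro[benzofuran-2(3H),2'-oxiran]-3-one (racemic; aryl cis to O1 on the oxirane)
Conditions: 30% aq H2O2, BnNMe3OH (cat.), THF–MeOH, 0 °C → rt
Reagents that add atoms: hydrogen peroxide, OO
Why: In this Weitz–Scheffer nucleophilic epoxidation, hydroperoxide adds only to the electron-poor enone alkene and ignores the two electron-rich prenyl alkenes, both faces react equally (racemate), and the two new centres take their relative configuration from the Z alkene because the peroxy enolate should close before it rotates into the more crowded rotamer.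

Step 9
Reactants: 17 aurone epoxide
Product: 21 5,7,4'-tris(methoxymethoxy)-6,8-diprenylflavonol, via iodohydrin alkoxide 18 (not isolated), via iodo diketone phenoxide 19 (not isolated), via chromane-3,4-dione 20 (not isolated)
Conditions: LiI (0.2 equiv), 4 Å molecular sieves, THF, 55 °C, Ar, dark
Reagents that add atoms: none
Why: Proposed new method: iodide, helped by lithium coordination to the oxirane oxygen, should attack the CH(aryl) carbon of 17 with inversion to give hemiketal alkoxide 18, which collapses to the 1,2-diketone by breaking the old O1–C bond and so frees the ring A phenoxide in 19. That phenoxide displaces the benzylic, carbonyl-flanked iodide in a 6-exo-tet closure that forms O1–C2 and six-membered ring C, and dione 20 enolises to the aromatic 3-hydroxypyran-4-one 21, which makes the sequence irreversible and gives LiI back. The closest known reaction types are the alkali stage of the Auwers flavonol synthesis, which runs through the bromo analogue of 18, the two-stage conversion of aurone epoxides into flavonols by way of their halohydrins, and the lithium halide catalysed isomerisation of epoxides; new here is the merger of these events under a catalytic halide in a neutral medium. No stereocentre remains, because both oxirane carbons end as the sp2 atoms C2 and C3, so neither the relative configuration of 17 nor the lability of the C–I centre matters. Regioselective opening is needed and is secured by the 4-alkoxyphenyl group, which stabilises positive charge build-up at the CH carbon, and by the spiro carbon being quaternary and next to a carbonyl. Halide capture must also outrun the 1,2-acyl shift typical of epoxy ketones under strong Lewis acids, which THF-solvated lithium paired with a very nucleophilic anion should ensure, and the absence of protic acid, oxidant or free halogen spares both prenyl alkenes and all three acetals.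

Step 10
Reactants: 21 5,7,4'-tris(methoxymethoxy)-6,8-diprenylflavonol
Product: 22 6,8-diprenylkaempferol
Conditions: HCl (1 M in MeOH), 40 °C, stopped at full conversion
Reagents that add atoms: none
Why: Acid-catalysed transacetalisation turns the three aryl MOM ethers into phenols and dimethoxymethane, and moderate temperature with short exposure should keep the freed ortho phenols from adding to the prenyl alkenes.

**Compound list**
1 | phloroglucinol | Oc1cc(O)cc(O)c1 | starting material
2 | 1,3,5-tris(methoxymethoxy)benzene | COCOc1cc(OCOC)cc(OCOC)c1 | intermediate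
3 | prenyl bromide (1-bromo-3-methylbut-2-ene) | CC(C)=CCBr | starting material
4 | [2,4,6-tris(methoxymethoxy)phenyl]lithium | [Li]c1c(OCOC)cc(OCOC)cc1OCOC | intermediate
5 | 1,3,5-tris(methoxymethoxy)-2-prenylbenzene | COCOc1cc(OCOC)c(CC=C(C)C)c(OCOC)c1 | intermediate
6 | [2,4,6-tris(methoxymethoxy)-3-prenylphenyl]lithium | [Li]c1c(OCOC)cc(OCOC)c(CC=C(C)C)c1OCOC | intermediate
7 | 1,3,5-tris(methoxymethoxy)-2,4-diprenylbenzene | COCOc1cc(OCOC)c(CC=C(C)C)c(OCOC)c1CC=C(C)C | intermediate
8 | 2-chloro-N-methoxy-N-methylacetamide | CON(C)C(=O)CCl | starting material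
9 | [2,4,6-tris(methoxymethoxy)-3,5-diprenylphenyl]lithium | [Li]c1c(OCOC)c(CC=C(C)C)c(OCOC)c(CC=C(C)C)c1OCOC | intermediate
10 | lithium 2-chloro-1-[methoxy(methyl)amino]-1-[2,4,6-tris(methoxymethoxy)-3,5-diprenylphenyl]ethanolate (racemic) | [Li]OC(CCl)(N(C)OC)c1c(OCOC)c(CC=C(C)C)c(OCOC)c(CC=C(C)C)c1OCOC | intermediate
11 | 2-chloro-1-[2,4,6-tris(methoxymethoxy)-3,5-diprenylphenyl]ethanone | O=C(CCl)c1c(OCOC)c(CC=C(C)C)c(OCOC)c(CC=C(C)C)c1OCOC | intermediate
12 | 2-chloro-1-[2-hydroxy-4,6-bis(methoxymethoxy)-3,5-diprenylphenyl]ethanone | O=C(CCl)c1c(O)c(CC=C(C)C)c(OCOC)c(CC=C(C)C)c1OCOC | intermediate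
13 | 4,6-bis(methoxymethoxy)-5,7-diprenylbenzofuran-3(2H)-one | O=C1COc2c(CC=C(C)C)c(OCOC)c(CC=C(C)C)c(OCOC)c12 | intermediate
14 | 4-hydroxybenzaldehyde | O=Cc1ccc(O)cc1 | starting material
15 | 4-(methoxymethoxy)benzaldehyde | COCOc1ccc(C=O)cc1 | intermediate
16 | (Z)-4,6,4'-tris(methoxymethoxy)-5,7-diprenylaurone | O=C1c2c(OCOC)c(CC=C(C)C)c(OCOC)c(CC=C(C)C)c2O/C1=C\c1ccc(OCOC)cc1 | intermediate
17 | 4,6,4'-tris(methoxymethoxy)-5,7-diprenylaurone epoxide (racemic, (2S*,3'S*), aryl cis to O1 on the oxirane) | O=C1c2c(OCOC)c(CC=C(C)C)c(OCOC)c(CC=C(C)C)c2O[C@]12O[C@H]2c1ccc(OCOC)cc1 | intermediate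
18 | lithium alkoxide of 2-hydroxy-2-{iodo[4-(methoxymethoxy)phenyl]methyl}-4,6-bis(methoxymethoxy)-5,7-diprenylbenzofuran-3(2H)-one (racemic, benzylic carbon inverted relative to 17) | O=C1c2c(OCOC)c(CC=C(C)C)c(OCOC)c(CC=C(C)C)c2O[C@@]1([O-])[C@H](I)c1ccc(OCOC)cc1.[Li+] | intermediate
19 | lithium 2-{3-iodo-3-[4-(methoxymethoxy)phenyl]-2-oxopropanoyl}-3,5-bis(methoxymethoxy)-4,6-diprenylphenolate (racemic, labile C–I centre) | [Li+].[O-]c1c(CC=C(C)C)c(OCOC)c(CC=C(C)C)c(OCOC)c1C(=O)C(=O)C(I)c1ccc(OCOC)cc1 | intermediate
20 | 5,7-bis(methoxymethoxy)-2-[4-(methoxymethoxy)phenyl]-6,8-diprenylchromane-3,4-dione (racemic) | O=C1C(=O)c2c(OCOC)c(CC=C(C)C)c(OCOC)c(CC=C(C)C)c2OC1c1ccc(OCOC)cc1 | intermediate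
21 | 5,7,4'-tris(methoxymethoxy)-6,8-diprenylflavonol (3-hydroxy-5,7-bis(methoxymethoxy)-2-[4-(methoxymethoxy)phenyl]-6,8-diprenyl-4H-chromen-4-one) | COCOc1ccc(cc1)-c1oc2c(CC=C(C)C)c(OCOC)c(CC=C(C)C)c(OCOC)c2c(=O)c1O | intermediate
22 | 6,8-diprenylkaempferol | CC(C)=CCc1c(O)c(CC=C(C)C)c2oc(-c3ccc(O)cc3)c(O)c(=O)c2c1O | target

**Total step count:** 10
**Longest linear sequence:** 9 (steps 1–5 and 7–10)

**Steps most likely to fail**

**Step 9.** The halide cycle may stall through reductive loss of iodide at the α-iodo ketone stage. Lithium-promoted acyl migration may also compete with halide capture.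
- The fallback splits the event into two known, stoichiometric operations, setting out from 17.
- LiBr and AcOH in THF at 0 °C should open the oxirane at the benzylic carbon. This gives the bromohydrin 2-{bromo[4-(methoxymethoxy)phenyl]methyl}-2-hydroxy-4,6-bis(methoxymethoxy)-5,7-diprenylbenzofuran-3(2H)-one F1, which is the hemiketal of the classical Auwers sequence and is taken on crude.
- KOH in EtOH at rt then brings about ring opening, displacement of bromide by the ring A phenoxide and enolisation. The route is rejoined at 21.

**Step 8.** Conjugate addition of hydroperoxide may be sluggish on an enone that carries four donor oxygens. The sensitive oxirane may also be opened by base during a long reaction time.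
- The fallback builds the oxirane by C–C bond formation (Darzens condensation) instead of by oxidation, setting out from 13.
- LiN(SiMe3)2 in THF at −78 °C followed by N-chlorosuccinimide should chlorinate the enolate faster than either prenyl alkene. This gives 2-chloro-4,6-bis(methoxymethoxy)-5,7-diprenylbenzofuran-3(2H)-one F2.
- Treating F2 and aldehyde 15 with KOt-Bu in THF (−40 °C → 0 °C) should give the chlorohydrin alkoxide and close it to 17, where the route is rejoined.
- The benzylic epimer of 17, the aurone epoxide with the aryl group cis to the C3 carbonyl F3, may accompany it and would be removed by chromatography.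

**Step 5.** Discrimination between the ortho and para MOM groups may be incomplete, which leads to over-deprotection. The fallback removes the need for selectivity and sets out from 11.
- HCl in MeOH at 40 °C cleaves all three acetals on purpose to give 2-chloro-1-(2,4,6-trihydroxy-3,5-diprenylphenyl)ethanone F4.
- NaOAc in MeOH at reflux closes 4,6-dihydroxy-5,7-diprenylbenzofuran-3(2H)-one F5.
- MOMCl with i-Pr2NEt in CH2Cl2 then re-protects both phenols. The route is rejoined at 13.

**Further compounds**
F1 | step 9 | 2-{bromo[4-(methoxymethoxy)phenyl]methyl}-2-hydroxy-4,6-bis(methoxymethoxy)-5,7-diprenylbenzofuran-3(2H)-one (racemic, anti opening of 17) | O=C1c2c(OCOC)c(CC=C(C)C)c(OCOC)c(CC=C(C)C)c2O[C@@]1(O)[C@H](Br)c1ccc(OCOC)cc1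
F2 | step 8 | 2-chloro-4,6-bis(methoxymethoxy)-5,7-diprenylbenzofuran-3(2H)-one (racemic) | O=C1C(Cl)Oc2c(CC=C(C)C)c(OCOC)c(CC=C(C)C)c(OCOC)c12
F3 | step 8 | 4,6,4'-tris(methoxymethoxy)-5,7-diprenylaurone epoxide, benzylic epimer of 17 (racemic, aryl cis to the C3 carbonyl) | O=C1c2c(OCOC)c(CC=C(C)C)c(OCOC)c(CC=C(C)C)c2O[C@]12O[C@@H]2c1ccc(OCOC)cc1
F4 | step 5 | 2-chloro-1-(2,4,6-trihydroxy-3,5-diprenylphenyl)ethanone | O=C(CCl)c1c(O)c(CC=C(C)C)c(O)c(CC=C(C)C)c1O
F5 | step 5 | 4,6-dihydroxy-5,7-diprenylbenzofuran-3(2H)-one | O=C1COc2c(CC=C(C)C)c(O)c(CC=C(C)C)c(O)c12
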